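**Maple reagent.** Counting one reagent per substrate lost, the maple run holds 7.98 mM of reagent at 4.00 min, 5.70 mM at 12.0 min, 3.18 mM at 30.0 min and 1.96 mM at 50.0 min. In the maple run left-handed product reaches 36.9 % at 50.0 min, which exceeds the 23 percentage points that left-handed substrate has given up, so right-handed substrate is turning into left-handed substrate (a dynamic kinetic resolution).

- maple: left-handed substrate 10 mM; right-handed substrate 10 mM; reagent 10 mM; free catalyst 0.50 mM; run made earlier
- flask: left-handed substrate 10 mM; reagent 20.0 mM; free catalyst 0.50 mM; right-handed substrate 10 mM; time 4.0 h

- maple (time / min: left-handed substrate / %, right-handed substrate / %, left-handed product / %): 4.00: 41.6, 48.3, 8.4; 12.0: 33.4, 45.1, 18.6; 20.0: 30.0, 41.6, 26.0; 30.0: 28.3, 37.6, 31.4; 50.0: 27.2, 32.6, 36.9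

(readings scatter by 0.3 percentage points)

1. part of the left-handed substrate and right-handed substrate charged together that has reacted at 4.0 h
2. excess of left-handed product over right-handed product in the product at 4.0 h
3. excess of right-handed substrate over left-handed substrate among what is left of the two at 4.0 h

- free catalyst is single-handed; left-handed substrate and right-handed substrate are mirror images of each other, charged as a racemate, each of them at the stated concentration
- an excess is the difference of the two amounts in percent of their sum
- an excess is below zero if the other one leads

**Fading strength.** The logarithmic fall of reagent per minute, divided by the mean left-handed substrate, reads 5.61 /M/min over the first interval but 4.36 /M/min over the last, the less certain reading. Read as a steady exponential fade, that is 0.00787 /min.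

**Working time.** In the flask, reagent matches the total substrate [T]. If the two substrates stay equal, [T] falls at κ times its square times the fading strength, with κ = 2.80 /M/min. Integrated, the reciprocal of [T] rises by κ times W, the working time: the minutes at undiminished strength that equal the real run. The fade gives W = 108 min for 4.0 h, so this reckoning expects 85.8 % reacted.

**Forecast.** The forecast gives 91.5 %, 80 % and 6 %, a conversion above this reckoning. Its grounds: “After fast early conversion, racemisation keeps the substrate nearly balanced, and loss follows second-order decay with about half the substrate reactive”.

**The flask.** The flask gives 69.8 %, 80.6 % and 0.686 %.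

    free catalyst → spent catalyst A (k = 0.0190 /min)
    free catalyst + right-handed substrate ⇌ catalyst intermediate B (K = 90.0 /M, k = 590 /M/min)
    free catalyst + left-handed substrate ⇌ catalyst intermediate A (K = 170 /M, k = 350 /M/min)
    reagent + catalyst intermediate A → free catalyst + left-handed product (k = 470 /M/min)
    reagent + catalyst intermediate B → free catalyst + right-handed product (k = 19.0 /M/min)
    2 free catalyst → spent catalyst B (k = 140 /M/min)
    left-handed substrate ⇌ right-handed substrate (k = 0.0330 /min)

In the flask at 4.00 h free catalyst stands at 0.740 % of its charge, spent catalyst A at 39.1 % and spent catalyst B at 59.8 %, with 30 % of the reagent left. That conversion means a working time of 41.1 min, against 108 min reckoned. Holding that time and scaling κ with the catalyst charge, the neighbour flask with 0.30 mM of free catalyst comes to 58.1 %; it gives 62.8 %.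

(All runs come from a simulation with made-up constants, noise included.)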